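The runs are simulated on assumed constants; the scatter is artificial.

Amounts first: the flask holds 0.036 M of starting material and 0.0432 M of reagent at 60 °C. Gamma is this flask followed so far, and zeta is the same charge at 45 °C.

the same everywhere: starting material 0.036 M; reagent 0.0432 M

| charge | temperature | remark | time |
|---|---|---|---|
| gamma | 60 °C | the very flask that is asked about, followed so far |  |
| zeta | 45 °C | run made earlier |  |
| flask | 60 °C |  | 3.0 d |

| run | time / h | tetra adduct / % |
|---|---|---|
| gamma | 8.00 | 11.8 |
| gamma | 15.0 | 13.1 |
| gamma | 25.0 | 13.9 |
| gamma | 30.0 | 12.5 |
| gamma | 40.0 | 13.0 |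
| gamma | 50.0 | 12.8 |
| gamma | 60.0 | 13.4 |
| zeta | 15.0 | 6.7 |
| zeta | 30.0 | 7.1 |
| zeta | 48.0 | 8.1 |
| zeta | 60.0 | 7.9 |
| zeta | 96.0 | 8.0 |
| zeta | 120 | 7.3 |

(readings scatter by 0.5 percentage points)

- Thursday's: at 3.0 d take out 90 % of the by-product then present, then wait 6.0 d
- Tuesday's: at 3.0 d raise the temperature by 20 K, then wait 6.0 d
- Saturday's: change nothing and wait 6.0 d more
- Sunday's: at 3.0 d add reagent, 50.0 % of the amount charged, then wait 6.0 d

- what is added takes up no volume worth counting
- the numbers in the tables scatter by 0.5 percentage points (one standard deviation)

* tetra adduct, in percent of the starting material first charged, at 3.0 d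
* the remedy with the largest gain of tetra adduct, or "none" below 2 percentage points (Thursday's / Tuesday's / Saturday's / Sunday's / none)
* tetra adduct present, in percent of the starting material first charged, after Tuesday's
* tetra adduct present, in percent of the starting material first charged, after Saturday's

Our ledger counts reagent. Going by its name, we take a tetra adduct to hold 4 reagent on one starting material, each releasing one by-product. Carrying a given fraction of the starting material the whole way then spends 3.33 times that fraction of the reagent charge; we call this the reagent price. The price stands above one, so the reagent charge pays for 30.0 % of the starting material, which is the first entry. The second entry comes from gamma, whose readings from 15.0 h to 60.0 h show no trend beyond their scatter of 0.5 percentage points and average 13.1 %. That reading costs 43.6 % of the reagent, which leaves 56.4 % unentered, and the books stay open until free reagent is known. Zeta levels off lower, at a reading of 7.68 %, so with the same charge the level moves with temperature. We therefore hold 13.1 % for now and for Saturday's, and we look to heat for a gain.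

The forecast reads “A flat level that rises with temperature points to an equilibrium, not a stall”, and it gives 13.1 % now, 13.1 % after Saturday's, and Tuesday's as best with 23.3 %.

The flask gives 13.1 %, with 13.1 % after Saturday's and Tuesday's best at 19.4 %.

    starting material + reagent → single product + by-product (k = 0.00990 /M/s, Ea = 51.0 kJ/mol)
    reagent + single product → bis adduct + by-product (k = 0.0120 /M/s, Ea = 71.0 kJ/mol)
    reagent + bis adduct → tris adduct + by-product (k = 0.0260 /M/s, Ea = 48.0 kJ/mol)
    reagent + tris adduct → tetra adduct + by-product (k = 0.0140 /M/s, Ea = 74.0 kJ/mol)
    2 starting material → homo dimer (k = 0.0440 /M/s, Ea = 56.0 kJ/mol)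
    tetra adduct ⇌ isomer of the product (K = 1.00, k = 4.50 × 10⁻⁴ /s, Ea = 89.0 kJ/mol, ΔH = −51.0 kJ/mol)
    (constants at 60 °C)

At 72.0 h this flask has 12.6 % of its reagent free and 0 % of its starting material, the limiting reagent by first exhaustion. At our price, the spent reagent pays for 26.2 % of the starting material carried the whole way. Tetra adduct accounts for 13.1 % of that, and the remaining 13.1 % matches the 13.1 % of isomer of the product, with single product at 0 %, bis adduct at 0 % and tris adduct at 0 %, so the reagent books close. The 73.8 % of the starting material in homo dimer holds no reagent.

In the neighbour flask charged with 0.0090 M of starting material, the price falls to 0.833, and with 54 % of its reagent free at 3.0 d the spent reagent pays for 55.2 % of its starting material. That neighbour flask computes to 27.5 % of tetra adduct and 27.5 % of isomer of the product.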